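Beta, charged with 0.0099 M of substrate, ends 6.44% short of full target, and gamma, with 0.039 M, ends 35.2% short. In logarithms that is 1.24: call it the loss slope, the powers of ten by which the share of substrate lost to side product climbs per power of ten of substrate charged.

| flask | substrate | partner | free catalyst | temperature | remark | time |
|---|---|---|---|---|---|---|
| beta | 0.0099 M | 0.060 M | 33 µM | 20 °C | run made earlier |  |
| gamma | 0.039 M | 0.060 M | 33 µM | 31 °C | run made earlier |  |
| eta | 0.11 M | 0.060 M | 33 µM | 20 °C | run made earlier |  |
| maple | 0.012 M | 0.0600 M | 33 µM | 25 °C |  | 4.0 h |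
| larch | 0.10 M | 0.0600 M | 33 µM | 25 °C |  | 4.0 h |
| cedar | 0.025 M | 0.0600 M | 33 µM | 25 °C |  | 4.0 h |
| oak | 0.050 M | 0.0600 M | 33 µM | 25 °C |  | 4.0 h |
| birch | 0.15 M | 0.0600 M | 33 µM | 25 °C |  | 4.0 h |

| run | time / h | target / % | substrate / % |
|---|---|---|---|
| beta | 0.833 | 93.6 | 0 |
| beta | 1.50 | 93.1 | 0 |
| beta | 2.50 | 93.3 | 0 |
| beta | 3.00 | 94.7 | 0 |
| beta | 4.00 | 93.1 | 0.8 |
| gamma | 0.333 | 64.3 | 0 |
| gamma | 0.667 | 64.8 | 0 |
| gamma | 1.00 | 65.1 | 0 |
| gamma | 2.00 | 64.9 | 0.3 |
| gamma | 4.00 | 64.8 | 0 |
| eta | 0.333 | 10.7 | 52.1 |
| eta | 1.00 | 12.7 | 7.3 |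
| eta | 2.00 | 10.3 | 1.7 |
| eta | 3.00 | 9.2 | 0.8 |
| eta | 4.00 | 9.2 | 0 |

(readings scatter by 0.5 percentage points)

- percentages count the substrate that a species holds: one side product counts as two
- what may be going on: substrate + target -> side product; partner <-> dormant form; catalyst intermediate C -> free catalyst + target; partner + catalyst intermediate A -> catalyst intermediate B; catalyst intermediate B <-> catalyst intermediate C; substrate + free catalyst -> catalyst intermediate A

* the flasks put in order of amount of target, in percent of the substrate charged, best first, at 4.0 h (maple / larch / cedar / oak / birch)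
* the same order at 12 min (maple / larch / cedar / oak / birch)
* the amount of target, in percent of the substrate charged of the flask you put first, at 4.0 h
* the amount of target, in percent of the substrate charged of the flask you put last, at 4.0 h

You can bracket each flask with two extremes. If catalysis finished before any side reaction began, target would equal the lesser charge, and with partner as limiting reagent the leftover substrate would then eat target one for one. That gives a ceiling of (2[partner] − [substrate])/[substrate], on the charges. Eta's ceiling is 9.09%, and eta reads 9.2%. If the side reaction outran catalysis instead, target would end at zero. Beta and gamma stand between these extremes, and the slope says where.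

Beta and gamma differ in temperature too, 20 °C against 31 °C, so the slope carries both changes; I draw the line across them, assuming 25 °C lies on it. Maple then loses 8.17%, cedar 20.3% and oak 47.9%, so oak keeps 52.1%. For larch the line passes 113%, so I take its ceiling, 20.0%. Birch's ceiling is −20.0%, below zero, so I expect no target there.

The forecast gives maple > cedar > oak > larch > birch at 4.0 h and maple > cedar > oak > larch > birch at 12 min, with 92.2% on top and 0% at the bottom, since “Birch exceeds 2×partner, so leftover substrate eats all target”. For oak it says about 42 per cent, where I reckon 52.1%.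

The flasks stand at maple > cedar > oak > larch > birch at 4.0 h and at maple > cedar > oak > larch > birch at 12 min, with maple at 91.8% and birch at 0% at 4.0 h, when birch keeps 20.0% of its substrate with partner at 0%.

    substrate + target → side product (k = 0.0407 M⁻¹ s⁻¹, Ea = 53.0 kJ mol⁻¹)
    partner ⇌ dormant form (K = 0.564, k = 0.00155 s⁻¹, Ea = 96.0 kJ mol⁻¹, ΔH = 11.0 kJ mol⁻¹)
    catalyst intermediate C → free catalyst + target (k = 9.92 s⁻¹, Ea = 77.0 kJ mol⁻¹)
    partner + catalyst intermediate A → catalyst intermediate B (k = 160 M⁻¹ s⁻¹, Ea = 38.0 kJ mol⁻¹)
    catalyst intermediate B ⇌ catalyst intermediate C (K = 14.0, k = 2.50 s⁻¹, Ea = 78.0 kJ mol⁻¹, ΔH = −10.0 kJ mol⁻¹)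
    substrate + free catalyst → catalyst intermediate A (k = 278 M⁻¹ s⁻¹, Ea = 42.0 kJ mol⁻¹)
    (constants at 25 °C)

Oak gives 54.9%, above both reckonings. The slope's loss of 20.3% for cedar stands against 21.0% of side product. In maple, half of the turning of catalyst intermediate B into catalyst intermediate C up to 4.0 h is done by 3.04 min, while the side reaction's rate constant at the charged substrate gives target a lifetime of 34.1 min, which is longer. Maple's slope loss was 8.17%, and at 4.00 h it holds 8.20% of side product.

The readings stem from a simulated flask on assumed constants; noise was put on by code.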